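**Retrosynthetic overview**
1. Target 20 ⇐ 19 by acidolysis of four 4-methoxybenzyl (PMB) groups; 19 ⇐ aniline 10 + acrylate 17 by Heck–Matsuda arylation, which makes the C7–vinyl bond of the (E)-propenoate.
2. 10 ⇐ nitro imide 8 by auxiliary cleavage and nitro reduction. The nitro group at C7 is a temporary SNAr activator and then the diazonium precursor, so the route removes it in step 11.
3. 8 ⇐ glycolyl imide 4 + aldehyde 6 in one pot: C2–C3 by auxiliary-controlled anti-aldol addition and O4–C4a by fluoride-triggered SNAr. This closes the dioxane ring, the only ring the route forms; the three benzene rings are bought.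
4. Enabling feature: in the 2,3-dihydro-1,4-benzodioxine, C2 is a glycolate α-carbon (bonded to O1 and the carboxyl, hence enolisable), C3 is an aldehyde-derived benzylic carbinol carbon, and benzo carbon C4a (bonded to O4) is para to C7, where the propenoate sits, so an acceptor at C7 activates C4a–F.
5. 17 ⇐ potassium (R)-glycidate 13 + aryl Grignard 14 (Cu-catalysed epoxide opening), then PMB ester formation and acryloylation.

Key step: step 4

Remark: the given descriptors define a cis-2,3-disubstituted (2R,3R)-benzodioxane (H-2 and H-3 on the same face) and an (R)-aryl-lactate; because cis 2-carbonyl derivatives can isomerise to trans under base, C2 is carried as the free acid after step 5 and no basic step follows.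

**Step 1**
Reactants: 1 (S)-4-benzyloxazolidin-2-one
Product: 2 (S)-4-benzyl-3-(bromoacetyl)oxazolidin-2-one
Conditions: n-BuLi, THF, −78 °C; BrCH2COBr, −78 → 0 °C
Reagents that add atoms: bromoacetyl bromide, BrCC(=O)Br
Why: N-acylation of the lithiated oxazolidinone, in which acyl substitution at the acid bromide is much faster than displacement of the α-bromide at low temperature and the auxiliary stereocentre is not involved.

**Step 2**
Reactants: 2 (S)-4-benzyl-3-(bromoacetyl)oxazolidin-2-one; 3 2-fluoro-5-nitrophenol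
Product: 4 (S)-4-benzyl-3-[(2-fluoro-5-nitrophenoxy)acetyl]oxazolidin-2-one
Conditions: K2CO3, acetone, 23 °C
Reagents that add atoms: none
Why: Williamson O-alkylation, in which the acidic nitrophenol is deprotonated by carbonate and its phenoxide displaces the activated α-bromo imide bromide by SN2 faster than it can attack a second fluoronitroarene.

**Step 3**
Reactants: 5 3,4-dihydroxybenzaldehyde
Product: 6 3,4-bis[(4-methoxybenzyl)oxy]benzaldehyde
Conditions: PMBCl, K2CO3, Bu4NI (cat.), DMF, 60 °C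
Reagents that add atoms: 4-methoxybenzyl chloride, COc1ccc(CCl)cc1
Why: Williamson ether synthesis on both phenols, giving ethers that are stable to amine base, fluoride, hydroperoxide, zinc and the diazonium chemistry that follow.

**Step 4**
Reactants: 4 (S)-4-benzyl-3-[(2-fluoro-5-nitrophenoxy)acetyl]oxazolidin-2-one; 6 3,4-bis[(4-methoxybenzyl)oxy]benzaldehyde
Product: 8 (S)-4-benzyl-3-{[(2R,3R)-3-{3,4-bis[(4-methoxybenzyl)oxy]phenyl}-7-nitro-2,3-dihydro-1,4-benzodioxin-2-yl]carbonyl}oxazolidin-2-one, via anti-aldol trimethylsilyl ether 7 (not isolated)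
Conditions: MgCl2 (20 mol%), Et3N, TMSCl, EtOAc, 23 °C; then evaporation, CsF, DMF, 0 → 23 °C
Reagents that add atoms: none
Why: Proposed new method: soft enolisation (MgCl2/Et3N) gives the magnesium-chelated (Z)-enolate of 4, which adds to 6 through a boat-like transition state and is trapped by TMSCl as silyl ether 7, so the anti adduct forms under kinetic control and cannot revert; CsF then unmasks the C3 alkoxide, which adds to the fluorine-bearing carbon para to the nitro group (Meisenheimer adduct) and expels fluoride, the released fluoride desilylating the next molecule. The closest known reaction types are the magnesium halide-catalysed anti-aldol reaction of N-acyloxazolidinones with aromatic aldehydes and the fluoride-triggered desilylative SNAr etherification of 4-fluoronitroarenes; their merger into one annulation that delivers a 1,4-benzodioxane has no direct precedent. The dioxane ring closes by 6-exo-trig attack of the alkoxide oxygen on the arene carbon (addition–elimination). C2 (R) is set by the (S)-benzyl group of the auxiliary, which shields one face of the chelated enolate, and C3 (R) by the anti topology of the aldol transition state; the SNAr stage breaks no bond at either centre, so the anti adduct maps onto the cis ring. The step needs anti over syn addition, one enolate face, and ring closure that outruns retro-aldol cleavage and attack on the auxiliary carbonyl: imide chelation (the electron-poor aryloxy oxygen is too weak a ligand to compete) and silyl trapping should secure the first two, and the para-nitro group together with the six-membered transition state should secure the third. Allylic 1,3-strain in imide 8 should disfavour enolisation at C2 under the fluoride conditions.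

**Step 5**
Reactants: 8 (S)-4-benzyl-3-{[(2R,3R)-3-{3,4-bis[(4-methoxybenzyl)oxy]phenyl}-7-nitro-2,3-dihydro-1,4-benzodioxin-2-yl]carbonyl}oxazolidin-2-one
Product: 9 (2R,3R)-3-{3,4-bis[(4-methoxybenzyl)oxy]phenyl}-7-nitro-2,3-dihydro-1,4-benzodioxine-2-carboxylic acid
Conditions: LiOH, H2O2 (30% aq.), THF–H2O, 0 °C; Na2SO3; then 1 M HCl to pH 3
Reagents that add atoms: hydrogen peroxide, OO
Why: Hydroperoxide cleavage of the N-acyloxazolidinone, in which the hydroperoxide anion attacks the exocyclic carbonyl, sulfite reduces the peracid, and the resulting carboxylate is no longer enolisable so that C2 should keep its configuration.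

**Step 6**
Reactants: 9 (2R,3R)-3-{3,4-bis[(4-methoxybenzyl)oxy]phenyl}-7-nitro-2,3-dihydro-1,4-benzodioxine-2-carboxylic acid
Product: 10 (2R,3R)-7-amino-3-{3,4-bis[(4-methoxybenzyl)oxy]phenyl}-2,3-dihydro-1,4-benzodioxine-2-carboxylic acid
Conditions: Zn dust, AcOH–THF, 0 → 23 °C
Reagents that add atoms: none
Why: Dissolving-metal reduction of the nitroarene to the aniline, which should leave the PMB ethers, the benzylic ring ether and both stereocentres untouched under weakly acidic conditions.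

**Step 7**
Reactants: 11 4-bromo-2-methoxyphenol
Product: 12 4-bromo-2-methoxy-1-[(4-methoxybenzyl)oxy]benzene
Conditions: PMBCl, K2CO3, DMF, 50 °C
Reagents that add atoms: 4-methoxybenzyl chloride, COc1ccc(CCl)cc1
Why: Williamson ether synthesis that masks the phenol before the Grignard reagent is made.

**Step 8**
Reactants: 12 4-bromo-2-methoxy-1-[(4-methoxybenzyl)oxy]benzene; 13 potassium (R)-oxirane-2-carboxylate
Product: 15 (R)-2-hydroxy-3-{3-methoxy-4-[(4-methoxybenzyl)oxy]phenyl}propanoic acid, via arylmagnesium bromide 14 (not isolated)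
Conditions: Mg, THF, 40 °C; then 13, CuI (10 mol%), THF, −30 → 0 °C; aq. HCl to pH 3
Reagents that add atoms: none
Why: Copper-catalysed ring opening of a glycidate salt by an aryl Grignard reagent at the unsubstituted epoxide carbon (SN2), which does not involve the stereocentre, so the (R) configuration of 13 is carried into the aryl-lactic acid.

**Step 9**
Reactants: 15 (R)-2-hydroxy-3-{3-methoxy-4-[(4-methoxybenzyl)oxy]phenyl}propanoic acid
Product: 16 4-methoxybenzyl (R)-2-hydroxy-3-{3-methoxy-4-[(4-methoxybenzyl)oxy]phenyl}propanoate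
Conditions: PMBCl, KHCO3, Bu4NI (cat.), DMF, 23 °C
Reagents that add atoms: 4-methoxybenzyl chloride, COc1ccc(CCl)cc1
Why: Carboxylate O-alkylation, in which hydrogen carbonate deprotonates only the acid so that the secondary alcohol stays free and the stereocentre is not touched.

**Step 10**
Reactants: 16 4-methoxybenzyl (R)-2-hydroxy-3-{3-methoxy-4-[(4-methoxybenzyl)oxy]phenyl}propanoate
Product: 17 4-methoxybenzyl (R)-2-(acryloyloxy)-3-{3-methoxy-4-[(4-methoxybenzyl)oxy]phenyl}propanoate
Conditions: acryloyl chloride, Et3N, CH2Cl2, −20 → 0 °C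
Reagents that add atoms: acryloyl chloride, C=CC(=O)Cl
Why: O-acylation of the secondary alcohol by the acid chloride, which breaks no bond at the stereocentre.

**Step 11**
Reactants: 10 (2R,3R)-7-amino-3-{3,4-bis[(4-methoxybenzyl)oxy]phenyl}-2,3-dihydro-1,4-benzodioxine-2-carboxylic acid; 17 4-methoxybenzyl (R)-2-(acryloyloxy)-3-{3-methoxy-4-[(4-methoxybenzyl)oxy]phenyl}propanoate
Product: 19 (2R,3R)-3-{3,4-bis[(4-methoxybenzyl)oxy]phenyl}-7-[(E)-3-{[(R)-1-[(4-methoxybenzyl)oxy]-3-{3-methoxy-4-[(4-methoxybenzyl)oxy]phenyl}-1-oxopropan-2-yl]oxy}-3-oxoprop-1-en-1-yl]-2,3-dihydro-1,4-benzodioxine-2-carboxylic acid, via arenediazonium acetate 18 (not isolated)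
Conditions: t-BuONO, Pd(OAc)2 (5 mol%), AcOH–MeCN, 0 → 40 °C
Reagents that add atoms: none
Why: Heck–Matsuda reaction with in situ diazotisation, in which the arenediazonium acetate adds oxidatively to zerovalent palladium formed from Pd(OAc)2 and syn-carbopalladation of the acrylate followed by syn β-hydride elimination should give the (E)-cinnamate under base-free conditions that spare the cis stereocentres and the PMB groups.

**Step 12**
Reactants: 19 (2R,3R)-3-{3,4-bis[(4-methoxybenzyl)oxy]phenyl}-7-[(E)-3-{[(R)-1-[(4-methoxybenzyl)oxy]-3-{3-methoxy-4-[(4-methoxybenzyl)oxy]phenyl}-1-oxopropan-2-yl]oxy}-3-oxoprop-1-en-1-yl]-2,3-dihydro-1,4-benzodioxine-2-carboxylic acid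
Product: 20 target
Conditions: TFA (10 vol%), C6HMe5, CH2Cl2, 0 °C
Reagents that add atoms: none
Why: Acidolysis of the three PMB ethers and the PMB ester with pentamethylbenzene as an irreversible Friedel–Crafts trap for the 4-methoxybenzyl cations, under dilute acid at 0 °C that should leave the cinnamate ester, the ring ether at C3 (its cation is destabilised by the neighbouring carboxyl) and all stereocentres intact.

**Compound list**
1 | (S)-4-benzyloxazolidin-2-one | O=C1N[C@@H](Cc2ccccc2)CO1 | starting material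
2 | (S)-4-benzyl-3-(bromoacetyl)oxazolidin-2-one | O=C(CBr)N1[C@@H](Cc2ccccc2)COC1=O | intermediate
3 | 2-fluoro-5-nitrophenol | Oc1cc([N+](=O)[O-])ccc1F | starting material
4 | (S)-4-benzyl-3-[(2-fluoro-5-nitrophenoxy)acetyl]oxazolidin-2-one | O=C(COc1cc([N+](=O)[O-])ccc1F)N1[C@@H](Cc2ccccc2)COC1=O | intermediate
5 | 3,4-dihydroxybenzaldehyde | O=Cc1ccc(O)c(O)c1 | starting material
6 | 3,4-bis[(4-methoxybenzyl)oxy]benzaldehyde | COc1ccc(COc2ccc(C=O)cc2OCc2ccc(OC)cc2)cc1 | intermediate
7 | (S)-4-benzyl-3-[(2R,3R)-3-{3,4-bis[(4-methoxybenzyl)oxy]phenyl}-2-(2-fluoro-5-nitrophenoxy)-3-(trimethylsilyloxy)propanoyl]oxazolidin-2-one | [O-][N+](=O)c1ccc(F)c(c1)O[C@@H](C(=O)N1[C@@H](Cc2ccccc2)COC1=O)[C@@H](c1ccc(OCc2ccc(OC)cc2)c(OCc2ccc(OC)cc2)c1)O[Si](C)(C)C | intermediate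
8 | (S)-4-benzyl-3-{[(2R,3R)-3-{3,4-bis[(4-methoxybenzyl)oxy]phenyl}-7-nitro-2,3-dihydro-1,4-benzodioxin-2-yl]carbonyl}oxazolidin-2-one | [O-][N+](=O)c1ccc2c(c1)O[C@@H](C(=O)N1[C@@H](Cc3ccccc3)COC1=O)[C@@H](c1ccc(OCc3ccc(OC)cc3)c(OCc3ccc(OC)cc3)c1)O2 | intermediate
9 | (2R,3R)-3-{3,4-bis[(4-methoxybenzyl)oxy]phenyl}-7-nitro-2,3-dihydro-1,4-benzodioxine-2-carboxylic acid | [O-][N+](=O)c1ccc2c(c1)O[C@@H](C(=O)O)[C@@H](c1ccc(OCc3ccc(OC)cc3)c(OCc3ccc(OC)cc3)c1)O2 | intermediate
10 | (2R,3R)-7-amino-3-{3,4-bis[(4-methoxybenzyl)oxy]phenyl}-2,3-dihydro-1,4-benzodioxine-2-carboxylic acid | Nc1ccc2c(c1)O[C@@H](C(=O)O)[C@@H](c1ccc(OCc3ccc(OC)cc3)c(OCc3ccc(OC)cc3)c1)O2 | intermediate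
11 | 4-bromo-2-methoxyphenol | COc1cc(Br)ccc1O | starting material
12 | 4-bromo-2-methoxy-1-[(4-methoxybenzyl)oxy]benzene | COc1ccc(COc2ccc(Br)cc2OC)cc1 | intermediate
13 | potassium (R)-oxirane-2-carboxylate | [K+].[O-]C(=O)[C@H]1CO1 | starting material
14 | {3-methoxy-4-[(4-methoxybenzyl)oxy]phenyl}magnesium bromide | COc1ccc(COc2ccc([Mg]Br)cc2OC)cc1 | intermediate
15 | (R)-2-hydroxy-3-{3-methoxy-4-[(4-methoxybenzyl)oxy]phenyl}propanoic acid | COc1ccc(COc2ccc(C[C@@H](O)C(=O)O)cc2OC)cc1 | intermediate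
16 | 4-methoxybenzyl (R)-2-hydroxy-3-{3-methoxy-4-[(4-methoxybenzyl)oxy]phenyl}propanoate | COc1ccc(COc2ccc(C[C@@H](O)C(=O)OCc3ccc(OC)cc3)cc2OC)cc1 | intermediate
17 | 4-methoxybenzyl (R)-2-(acryloyloxy)-3-{3-methoxy-4-[(4-methoxybenzyl)oxy]phenyl}propanoate | COc1ccc(COc2ccc(C[C@@H](OC(=O)C=C)C(=O)OCc3ccc(OC)cc3)cc2OC)cc1 | intermediate
18 | (2R,3R)-3-{3,4-bis[(4-methoxybenzyl)oxy]phenyl}-2-carboxy-2,3-dihydro-1,4-benzodioxine-7-diazonium acetate | CC(=O)[O-].N#[N+]c1ccc2c(c1)O[C@@H](C(=O)O)[C@@H](c1ccc(OCc3ccc(OC)cc3)c(OCc3ccc(OC)cc3)c1)O2 | intermediate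
19 | (2R,3R)-3-{3,4-bis[(4-methoxybenzyl)oxy]phenyl}-7-[(E)-3-{[(R)-1-[(4-methoxybenzyl)oxy]-3-{3-methoxy-4-[(4-methoxybenzyl)oxy]phenyl}-1-oxopropan-2-yl]oxy}-3-oxoprop-1-en-1-yl]-2,3-dihydro-1,4-benzodioxine-2-carboxylic acid | COc1cc(C[C@@H](OC(=O)/C=C/c2ccc3c(c2)O[C@@H](C(=O)O)[C@@H](c2ccc(OCc4ccc(OC)cc4)c(OCc4ccc(OC)cc4)c2)O3)C(=O)OCc2ccc(OC)cc2)ccc1OCc1ccc(OC)cc1 | intermediate
20 | (2R,3R)-7-[(E)-3-{[(R)-1-carboxy-2-(4-hydroxy-3-methoxyphenyl)ethoxy]}-3-oxoprop-1-en-1-yl]-3-(3,4-dihydroxyphenyl)-2,3-dihydro-1,4-benzodioxine-2-carboxylic acid | COc1cc(C[C@@H](OC(=O)/C=C/c2ccc3c(c2)O[C@@H](C(=O)O)[C@@H](c2ccc(O)c(O)c2)O3)C(=O)O)ccc1O | target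

**Total steps:** 12. **Longest linear sequence:** 7 steps (1, 2, 4, 5, 6, 11, 12).

**Steps most likely to fail**

Step 4. The α-aryloxy imide may not follow the anti and facial preferences of alkyl imides in the aldol stage. Once the alkoxide is unmasked, retro-aldol cleavage or acyl transfer to the auxiliary carbonyl could compete with ring closure. The enolate oxygen could also arylate intramolecularly before the aldehyde is captured. The fallback uses known chemistry, sets out from aldehyde 6 and returns at acid 9. It closes the ring at the other C–O bond with inversion. (R)-4-Benzyloxazolidin-2-one is acylated as in step 1 to (R)-4-benzyl-3-(bromoacetyl)oxazolidin-2-one F1. 4-Nitrocatechol is mono-allylated at the more acidic hydroxyl para to the nitro group (allyl bromide, KHCO3, DMF) to 2-(allyloxy)-5-nitrophenol F2. F1 and F2 are joined (K2CO3, acetone) to (R)-4-benzyl-3-{[2-(allyloxy)-5-nitrophenoxy]acetyl}oxazolidin-2-one F3. A boron-mediated Evans syn-aldol reaction of F3 with 6 (Bu2BOTf, i-Pr2NEt, CH2Cl2, −78 °C) should give (R)-4-benzyl-3-[(2R,3S)-2-[2-(allyloxy)-5-nitrophenoxy]-3-{3,4-bis[(4-methoxybenzyl)oxy]phenyl}-3-hydroxypropanoyl]oxazolidin-2-one F4. Deallylation (Pd(PPh3)4, morpholine, THF) should give (R)-4-benzyl-3-[(2R,3S)-3-{3,4-bis[(4-methoxybenzyl)oxy]phenyl}-3-hydroxy-2-(2-hydroxy-5-nitrophenoxy)propanoyl]oxazolidin-2-one F5. Intramolecular Mitsunobu etherification (PPh3, DIAD, THF, 0 °C) should close the ring with inversion at C3 to (R)-4-benzyl-3-{[(2R,3R)-3-{3,4-bis[(4-methoxybenzyl)oxy]phenyl}-7-nitro-2,3-dihydro-1,4-benzodioxin-2-yl]carbonyl}oxazolidin-2-one F6. LiOH/H2O2 cleavage as in step 5 then gives 9.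

Step 11. Triazene formation between the diazonium salt and unreacted electron-rich aniline, or reductive loss of the diazonium group, may outpace carbopalladation of the bulky acrylate. The fallback sets out from aniline 10 and returns at 19. Sandmeyer-type iodination (t-BuONO, I2, MeCN) converts 10 into (2R,3R)-3-{3,4-bis[(4-methoxybenzyl)oxy]phenyl}-7-iodo-2,3-dihydro-1,4-benzodioxine-2-carboxylic acid F7. F7 is then coupled with 17 in a ligand-free Mizoroki–Heck reaction (Pd(OAc)2, Bu4NCl, NaHCO3, DMF, 60 °C), in which the acid reacts as its non-enolisable carboxylate.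

Step 5. Hydroxide may cause β-elimination of the nitrophenoxide oxygen from the imide (opening of the dioxane ring) followed by re-addition with epimerisation to the trans isomer, or it may attack the ring carbonyl of the auxiliary. The fallback sets out from imide 8 and returns at acid 9. Reductive removal of the auxiliary (LiBH4, THF, 0 °C) gives [(2S,3R)-3-{3,4-bis[(4-methoxybenzyl)oxy]phenyl}-7-nitro-2,3-dihydro-1,4-benzodioxin-2-yl]methanol F8, which no longer has an acidic C2–H. Oxidation of F8 with TEMPO (cat.) and PhI(OAc)2 in MeCN–H2O then gives 9.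

**Further compounds**
F1 | step 4 | (R)-4-benzyl-3-(bromoacetyl)oxazolidin-2-one | O=C(CBr)N1[C@H](Cc2ccccc2)COC1=O
F2 | step 4 | 2-(allyloxy)-5-nitrophenol | Oc1cc([N+](=O)[O-])ccc1OCC=C
F3 | step 4 | (R)-4-benzyl-3-{[2-(allyloxy)-5-nitrophenoxy]acetyl}oxazolidin-2-one | C=CCOc1ccc([N+](=O)[O-])cc1OCC(=O)N1[C@H](Cc2ccccc2)COC1=O
F4 | step 4 | (R)-4-benzyl-3-[(2R,3S)-2-[2-(allyloxy)-5-nitrophenoxy]-3-{3,4-bis[(4-methoxybenzyl)oxy]phenyl}-3-hydroxypropanoyl]oxazolidin-2-one | C=CCOc1ccc([N+](=O)[O-])cc1O[C@@H](C(=O)N1[C@H](Cc2ccccc2)COC1=O)[C@H](c1ccc(OCc2ccc(OC)cc2)c(OCc2ccc(OC)cc2)c1)O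
F5 | step 4 | (R)-4-benzyl-3-[(2R,3S)-3-{3,4-bis[(4-methoxybenzyl)oxy]phenyl}-3-hydroxy-2-(2-hydroxy-5-nitrophenoxy)propanoyl]oxazolidin-2-one | Oc1ccc([N+](=O)[O-])cc1O[C@@H](C(=O)N1[C@H](Cc2ccccc2)COC1=O)[C@H](c1ccc(OCc2ccc(OC)cc2)c(OCc2ccc(OC)cc2)c1)O
F6 | step 4 | (R)-4-benzyl-3-{[(2R,3R)-3-{3,4-bis[(4-methoxybenzyl)oxy]phenyl}-7-nitro-2,3-dihydro-1,4-benzodioxin-2-yl]carbonyl}oxazolidin-2-one | [O-][N+](=O)c1ccc2c(c1)O[C@@H](C(=O)N1[C@H](Cc3ccccc3)COC1=O)[C@@H](c1ccc(OCc3ccc(OC)cc3)c(OCc3ccc(OC)cc3)c1)O2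
F7 | step 11 | (2R,3R)-3-{3,4-bis[(4-methoxybenzyl)oxy]phenyl}-7-iodo-2,3-dihydro-1,4-benzodioxine-2-carboxylic acid | Ic1ccc2c(c1)O[C@@H](C(=O)O)[C@@H](c1ccc(OCc3ccc(OC)cc3)c(OCc3ccc(OC)cc3)c1)O2
F8 | step 5 | [(2S,3R)-3-{3,4-bis[(4-methoxybenzyl)oxy]phenyl}-7-nitro-2,3-dihydro-1,4-benzodioxin-2-yl]methanol | [O-][N+](=O)c1ccc2c(c1)O[C@@H](CO)[C@@H](c1ccc(OCc3ccc(OC)cc3)c(OCc3ccc(OC)cc3)c1)O2
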